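What is left of J at 20 min is the leftover to reckon, although the runs read c_L, not c_J.

| flask | J | D | remark | time |
|---|---|---|---|---|
| summer | 1 M | 1.1 M | the very flask that is asked about, followed so far |  |
| spring | 0.50 M | 1.1 M | run made earlier |  |
| flask | 1.0 M | 1.10 M |  | 20 min |

| summer: time / min | summer: L / % | spring: time / min | spring: L / % |
|---|---|---|---|
| 0.250 | 1 | 0.667 | 5 |
| 0.667 | 6 | 1.00 | 10 |
| 1.33 | 9 | 2.00 | 14 |
| 2.00 | 14 | 3.00 | 19 |
| 3.00 | 20 | 5.00 | 26 |
| 4.00 | 23 | 8.00 | 33 |

(each reading ± 1.5 percentage points)

- amount of L in percent of the J charged, at 1.0 min, 5.0 min and 20 min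

Which given number has to be known well? The charge c_J matters little for a percentage: the summer run at 1 M and the spring run at 0.50 M both read 14% at 2.00 min, so J behaves as about first order and a slip in c_J moves the percentage little. The charge c_D stands at 1.10 M in the flask and in both runs, so its order stays untested and costs nothing here. The readings at 1.0 min and 5.0 min fall inside the runs, so an error there stays near the scatter of 1.5 percentage points. The point at 20 min lies beyond the last reading at 8.00 min, so it hangs on the late slope.

In the spring run L forms at 0.0700 min⁻¹ of the charge up to 2.00 min, but at 0.0233 min⁻¹ between 5.00 min and 8.00 min. Over the 5.50 min between these midpoints, that fall gives a decay constant of 0.200 min⁻¹. This constant times the time is the count of turnovers, 3.99 at 20 min. The feed left is then e to the minus count, 1.85%, and a count of 2.99 would leave 5.03%, small in either case. Taking L to stay L, the spring reading at 8.00 min gives a plateau of 41.4%, so the reckoning here gives 7.50%, 26.2% and 40.6%.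

The forecast gives 7.5%, 26.5% and 45%, more than this reckoning at the end, and calls that last value “the uncertain one, with a skew upward”.

The flask gives 7.78%, 26.6% and 33.5%.

    J → E (k = 0.0720 min⁻¹)
    J + D ⇌ G (K = 30.0 L mol⁻¹, k = 0.0200 L mol⁻¹ min⁻¹)
    J → L (k = 0.0860 min⁻¹)
    L ⇌ Z (K = 13.0, k = 0.0230 min⁻¹)

At 20.0 min the flask holds 2.86% of J, a count of 3.55 turnovers against the 3.99 reckoned from the scattered spring readings, and L is made at 0.331 of the rate at which it is used up, each step taken net, while c_L has gone from 34.6% at 10.0 min to 33.5%. The passing of L into Z, with a half-life of 30 min by its forward rate, has a net turnover of 13.3% of the J charged up to 20 min.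

Readings and results stem from a simulated flask on assumed constants, noise included.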